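## Retrosynthetic overview
1. The target (erythro, 7S,8R) comes from global desilylation of its tetra-TBS ether. The C7 carbinol comes from Mitsunobu inversion of the threo (7R,8R) alcohol.
2. The threo 1,3-diol comes from reductive removal of the auxiliary from an Evans syn-aldol adduct. Key bond C7–C8: boron enolate of an N-(aryloxyacetyl)oxazolidinone plus an aryl aldehyde.
3. The aldehyde fragment comes from vanillin and 1,3-di-O-TBS-glycerol by Mitsunobu etherification.
4. The imide fragment comes from 4-allyl-2,6-dimethoxyphenol and ethyl bromoacetate, followed by hydroboration–oxidation, silylation, saponification and acylation of (S)-4-benzyloxazolidin-2-one.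
5. No ring is formed. Arene rings A and B are bought intact, and the oxazolidinone ring is only carried and then removed.

Assumption and abbreviations: lignan numbering is used (C7 benzylic carbinol, C8 aryloxy carbon, C9 CH2OH). The SMILES decodes as (7S,8R), and the glycerol C2 bears two identical arms, so it is not a stereocentre. TBS = tert-butyldimethylsilyl and TBSO = tert-butyldimethylsilyloxy.

## Route

Step 1
Reactants: 1 glycerol
Product: 2 1,3-bis(TBSO)propan-2-ol
Conditions: TBSCl (2.05 equiv), imidazole (4 equiv), CH2Cl2/DMF, 0 °C to rt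
Reagents that add atoms: tert-butyldimethylsilyl chloride (TBSCl), CC(C)(C)[Si](C)(C)Cl
Why: Silyl ether formation is much faster at the two primary hydroxyls than at the flanked secondary one, so two equivalents of TBSCl leave only the C2 hydroxyl free, and no stereocentre is involved.

Step 2
Reactants: 2 1,3-bis(TBSO)propan-2-ol; 3 vanillin
Product: 5 4-{[1,3-bis(TBSO)propan-2-yl]oxy}-3-methoxybenzaldehyde, via alkoxyphosphonium salt 4 (not isolated)
Conditions: PPh3 (1.3 equiv), DIAD (1.3 equiv), THF, 0 °C to rt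
Reagents that add atoms: triphenylphosphine, c1ccc(cc1)P(c1ccccc1)c1ccccc1 (its atoms stay only in 4; nothing from a reagent stays in 5)
Why: In this Mitsunobu etherification the acidic phenol of vanillin displaces Ph3PO from 4 under neutral conditions that avoid base-induced silyl migration, and the attacked carbon has two identical arms, so no stereocentre arises.

Step 3
Reactants: 6 4-allyl-2,6-dimethoxyphenol; 7 ethyl bromoacetate
Product: 8 ethyl 2-(4-allyl-2,6-dimethoxyphenoxy)acetate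
Conditions: K2CO3 (2 equiv), acetone, reflux
Reagents that add atoms: none
Why: This is a Williamson ether synthesis in which the phenolate attacks an unhindered, activated primary bromide by SN2, so the two ortho methoxy groups do not interfere.

Step 4
Reactants: 8 ethyl 2-(4-allyl-2,6-dimethoxyphenoxy)acetate
Product: 10 ethyl 2-[4-(3-hydroxypropyl)-2,6-dimethoxyphenoxy]acetate, via B-alkyl-9-BBN adduct 9 (not isolated)
Conditions: 9-BBN (1.3 equiv), THF, 0 °C to rt; then 30% H2O2, 3 M aq NaOAc, 0 °C to rt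
Reagents that add atoms: hydrogen peroxide, OO; 9-borabicyclo[3.3.1]nonane (9-BBN), B1C2CCCC1CCC2 (its atoms stay only in 9)
Why: Brown hydroboration–oxidation with bulky 9-BBN gives the anti-Markovnikov primary alcohol, 9-BBN ignores the ester, and the acetate-buffered peroxide oxidation avoids saponification.

Step 5
Reactants: 10 ethyl 2-[4-(3-hydroxypropyl)-2,6-dimethoxyphenoxy]acetate
Product: 11 ethyl 2-{4-[3-(TBSO)propyl]-2,6-dimethoxyphenoxy}acetate
Conditions: TBSCl (1.2 equiv), imidazole (2 equiv), CH2Cl2, 0 °C to rt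
Reagents that add atoms: tert-butyldimethylsilyl chloride (TBSCl), CC(C)(C)[Si](C)(C)Cl
Why: Standard silyl ether protection of the only free hydroxyl makes every distal alcohol of the final molecule removable by fluoride alone.

Step 6
Reactants: 11 ethyl 2-{4-[3-(TBSO)propyl]-2,6-dimethoxyphenoxy}acetate
Product: 12 2-{4-[3-(TBSO)propyl]-2,6-dimethoxyphenoxy}acetic acid
Conditions: LiOH·H2O (2 equiv), THF/MeOH/H2O, 0 °C to rt; then cold 0.5 M HCl to pH 4
Reagents that add atoms: lithium hydroxide, [Li+].[OH-]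
Why: Saponification of an unhindered, inductively activated ethyl ester is fast at or below rt, and the primary alkyl TBS ether survives both the base and the brief cold acidification.

Step 7
Reactants: 12 2-{4-[3-(TBSO)propyl]-2,6-dimethoxyphenoxy}acetic acid; 13 (S)-4-benzyloxazolidin-2-one
Product: 15 (S)-4-benzyl-3-(2-{4-[3-(TBSO)propyl]-2,6-dimethoxyphenoxy}acetyl)oxazolidin-2-one, via mixed pivalic anhydride 14 (not isolated)
Conditions: PivCl (1.05 equiv), Et3N (2.5 equiv), THF, −20 °C; then LiCl (1.1 equiv), 13, −20 °C to rt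
Reagents that add atoms: pivaloyl chloride, CC(C)(C)C(=O)Cl (its atoms stay only in 14)
Why: In this mixed-anhydride N-acylation the LiCl/Et3N-activated oxazolidinone attacks the less hindered carbonyl of 14, and the auxiliary stereocentre is not touched.

Step 8
Reactants: 15 (S)-4-benzyl-3-(2-{4-[3-(TBSO)propyl]-2,6-dimethoxyphenoxy}acetyl)oxazolidin-2-one; 5 4-{[1,3-bis(TBSO)propan-2-yl]oxy}-3-methoxybenzaldehyde
Product: 18 (4S)-4-benzyl-3-[(2S,3R)-3-(4-{[1,3-bis(TBSO)propan-2-yl]oxy}-3-methoxyphenyl)-2-{4-[3-(TBSO)propyl]-2,6-dimethoxyphenoxy}-3-hydroxypropanoyl]oxazolidin-2-one (syn adduct), via Z-boron enolate 16 (not isolated), via boron aldolate 17 (not isolated)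
Conditions: Bu2BOTf (1.15 equiv), Et3N (1.3 equiv), CH2Cl2, −78 to 0 °C; 5 (1.05 equiv), −78 to 0 °C; then pH 7 buffer, MeOH, 30% H2O2, 0 °C
Reagents that add atoms: dibutylboron triflate, CCCCB(CCCC)OS(=O)(=O)C(F)(F)F (its Bu2B unit stays only in 16 and 17)
Why: In this Evans syn aldol, Z-enolate 16 reacts through a closed Zimmerman–Traxler chair on the face away from the benzyl group of the (S)-auxiliary, forging C7–C8 and setting C8 in its final spatial sense (8R after reduction) and C7 as 7R with a syn (threo) relationship.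

Step 9
Reactants: 18 syn aldol adduct
Product: 19 (1R,2R)-1-(4-{[1,3-bis(TBSO)propan-2-yl]oxy}-3-methoxyphenyl)-2-{4-[3-(TBSO)propyl]-2,6-dimethoxyphenoxy}propane-1,3-diol (threo; 7R,8R)
Conditions: NaBH4 (4 equiv), THF/H2O (4:1), 0 °C to rt
Reagents that add atoms: none
Why: Reductive auxiliary cleavage works because hydride attacks the more electrophilic exocyclic imide carbonyl and takes it down to CH2OH (C9) without touching C7 or C8, and the oxazolidinone is recovered.

Step 10
Reactants: 19 threo diol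
Product: 20 (1R,2R)-3-(TBSO)-1-(4-{[1,3-bis(TBSO)propan-2-yl]oxy}-3-methoxyphenyl)-2-{4-[3-(TBSO)propyl]-2,6-dimethoxyphenoxy}propan-1-ol (threo)
Conditions: TBSCl (1.05 equiv), imidazole (2 equiv), CH2Cl2, −10 to 0 °C
Reagents that add atoms: tert-butyldimethylsilyl chloride (TBSCl), CC(C)(C)[Si](C)(C)Cl
Why: Chemoselective silylation succeeds because the primary C9 hydroxyl reacts far faster than the secondary benzylic C7 hydroxyl, which is crowded by the 2,6-dimethoxyphenoxy group.

Step 11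
Reactants: 20 threo C9-silyl ether alcohol
Product: 22 (1S,2R)-3-(TBSO)-1-(4-{[1,3-bis(TBSO)propan-2-yl]oxy}-3-methoxyphenyl)-2-{4-[3-(TBSO)propyl]-2,6-dimethoxyphenoxy}propyl 4-nitrobenzoate (erythro), via alkoxyphosphonium salt 21 (not isolated)
Conditions: 4-O2NC6H4CO2H (3 equiv), PPh3 (3 equiv), DIAD (3 equiv), toluene, −10 °C to rt
Reagents that add atoms: 4-nitrobenzoic acid, OC(=O)c1ccc(cc1)[N+](=O)[O-]; triphenylphosphine, c1ccc(cc1)P(c1ccccc1)c1ccccc1 (its atoms stay only in 21)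
Why: In this Mitsunobu inversion (Martin–Dodge variant for hindered alcohols) the acidic 4-nitrobenzoate displaces Ph3PO from 21 by SN2 in a non-polar solvent, turning C7 from R to S, while C8 is untouched, so any leakage gives only a separable diastereomer.

Step 12
Reactants: 22 erythro 4-nitrobenzoate
Product: 23 (1S,2R)-3-(TBSO)-1-(4-{[1,3-bis(TBSO)propan-2-yl]oxy}-3-methoxyphenyl)-2-{4-[3-(TBSO)propyl]-2,6-dimethoxyphenoxy}propan-1-ol (erythro)
Conditions: K2CO3 (0.5 equiv), MeOH/THF (2:1), 0 °C to rt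
Reagents that add atoms: none
Why: Base-catalysed transesterification (methanolysis) of the activated ester proceeds by acyl–oxygen cleavage, so the C7–O bond and the new 7S configuration are retained and the alkyl TBS ethers survive.

Step 13
Reactants: 23 erythro tetra-TBS ether
Product: 24 (1S,2R)-1-{4-[(1,3-dihydroxypropan-2-yl)oxy]-3-methoxyphenyl}-2-[4-(3-hydroxypropyl)-2,6-dimethoxyphenoxy]propane-1,3-diol (target; 7S,8R)
Conditions: TBAF (6 equiv), AcOH (6 equiv), THF, rt; chromatography on SiO2 (CH2Cl2/MeOH)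
Reagents that add atoms: none
Why: Fluoride-driven desilylation removes all four primary TBS ethers at near-neutral pH, which avoids the acid that would ionise and epimerise the electron-rich benzylic C7 carbinol.

## Compound list
1 | glycerol | OCC(O)CO | starting material
2 | 1,3-bis(tert-butyldimethylsilyloxy)propan-2-ol | CC(C)(C)[Si](C)(C)OCC(O)CO[Si](C)(C)C(C)(C)C | intermediate
3 | vanillin (4-hydroxy-3-methoxybenzaldehyde) | COc1cc(C=O)ccc1O | starting material
4 | [1,3-bis(TBSO)propan-2-yloxy]triphenylphosphonium 4-formyl-2-methoxyphenolate | CC(C)(C)[Si](C)(C)OCC(CO[Si](C)(C)C(C)(C)C)O[P+](c1ccccc1)(c1ccccc1)c1ccccc1.COc1cc(C=O)ccc1[O-] | intermediate (not isolated)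
5 | 4-{[1,3-bis(TBSO)propan-2-yl]oxy}-3-methoxybenzaldehyde | COc1cc(C=O)ccc1OC(CO[Si](C)(C)C(C)(C)C)CO[Si](C)(C)C(C)(C)C | intermediate
6 | 4-allyl-2,6-dimethoxyphenol | C=CCc1cc(OC)c(O)c(OC)c1 | starting material
7 | ethyl bromoacetate | CCOC(=O)CBr | starting material
8 | ethyl 2-(4-allyl-2,6-dimethoxyphenoxy)acetate | CCOC(=O)COc1c(OC)cc(CC=C)cc1OC | intermediate
9 | ethyl 2-{4-[3-(9-borabicyclo[3.3.1]nonan-9-yl)propyl]-2,6-dimethoxyphenoxy}acetate | CCOC(=O)COc1c(OC)cc(CCCB2C3CCCC2CCC3)cc1OC | intermediate (not isolated)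
10 | ethyl 2-[4-(3-hydroxypropyl)-2,6-dimethoxyphenoxy]acetate | CCOC(=O)COc1c(OC)cc(CCCO)cc1OC | intermediate
11 | ethyl 2-{4-[3-(TBSO)propyl]-2,6-dimethoxyphenoxy}acetate | CCOC(=O)COc1c(OC)cc(CCCO[Si](C)(C)C(C)(C)C)cc1OC | intermediate
12 | 2-{4-[3-(TBSO)propyl]-2,6-dimethoxyphenoxy}acetic acid | OC(=O)COc1c(OC)cc(CCCO[Si](C)(C)C(C)(C)C)cc1OC | intermediate
13 | (S)-4-benzyloxazolidin-2-one | O=C1N[C@@H](Cc2ccccc2)CO1 | starting material
14 | mixed anhydride of 12 and pivalic acid | CC(C)(C)C(=O)OC(=O)COc1c(OC)cc(CCCO[Si](C)(C)C(C)(C)C)cc1OC | intermediate (not isolated)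
15 | (S)-4-benzyl-3-(2-{4-[3-(TBSO)propyl]-2,6-dimethoxyphenoxy}acetyl)oxazolidin-2-one | O=C(COc1c(OC)cc(CCCO[Si](C)(C)C(C)(C)C)cc1OC)N1[C@@H](Cc2ccccc2)COC1=O | intermediate
16 | (Z)-dibutylboron enolate of 15 | CCCCB(CCCC)O/C(=C\Oc1c(OC)cc(CCCO[Si](C)(C)C(C)(C)C)cc1OC)N1[C@@H](Cc2ccccc2)COC1=O | intermediate (not isolated)
17 | dibutylboron aldolate of 18 (2S,3R; 4S) | COc1cc([C@@H](OB(CCCC)CCCC)[C@@H](C(=O)N3[C@@H](Cc4ccccc4)COC3=O)Oc2c(OC)cc(CCCO[Si](C)(C)C(C)(C)C)cc2OC)ccc1OC(CO[Si](C)(C)C(C)(C)C)CO[Si](C)(C)C(C)(C)C | intermediate (not isolated)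
18 | syn aldol adduct, (4S)-auxiliary, (2S,3R)-acyl chain | COc1cc([C@@H](O)[C@@H](C(=O)N3[C@@H](Cc4ccccc4)COC3=O)Oc2c(OC)cc(CCCO[Si](C)(C)C(C)(C)C)cc2OC)ccc1OC(CO[Si](C)(C)C(C)(C)C)CO[Si](C)(C)C(C)(C)C | intermediate
19 | threo-(1R,2R)-1,3-diol, three distal OTBS | COc1cc([C@@H](O)[C@@H](CO)Oc2c(OC)cc(CCCO[Si](C)(C)C(C)(C)C)cc2OC)ccc1OC(CO[Si](C)(C)C(C)(C)C)CO[Si](C)(C)C(C)(C)C | intermediate
20 | threo-(1R,2R)-C7 alcohol, four OTBS | COc1cc([C@@H](O)[C@@H](CO[Si](C)(C)C(C)(C)C)Oc2c(OC)cc(CCCO[Si](C)(C)C(C)(C)C)cc2OC)ccc1OC(CO[Si](C)(C)C(C)(C)C)CO[Si](C)(C)C(C)(C)C | intermediate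
21 | C7-alkoxytriphenylphosphonium 4-nitrobenzoate of 20 (C7 configuration as in 20) | COc1cc([C@@H](O[P+](c3ccccc3)(c3ccccc3)c3ccccc3)[C@@H](CO[Si](C)(C)C(C)(C)C)Oc2c(OC)cc(CCCO[Si](C)(C)C(C)(C)C)cc2OC)ccc1OC(CO[Si](C)(C)C(C)(C)C)CO[Si](C)(C)C(C)(C)C.[O-]C(=O)c1ccc(cc1)[N+](=O)[O-] | intermediate (not isolated)
22 | erythro-(1S,2R)-C7 4-nitrobenzoate, four OTBS | COc1cc([C@H](OC(=O)c3ccc(cc3)[N+](=O)[O-])[C@@H](CO[Si](C)(C)C(C)(C)C)Oc2c(OC)cc(CCCO[Si](C)(C)C(C)(C)C)cc2OC)ccc1OC(CO[Si](C)(C)C(C)(C)C)CO[Si](C)(C)C(C)(C)C | intermediate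
23 | erythro-(1S,2R)-C7 alcohol, four OTBS | COc1cc([C@H](O)[C@@H](CO[Si](C)(C)C(C)(C)C)Oc2c(OC)cc(CCCO[Si](C)(C)C(C)(C)C)cc2OC)ccc1OC(CO[Si](C)(C)C(C)(C)C)CO[Si](C)(C)C(C)(C)C | intermediate
24 | (1S,2R)-1-{4-[(1,3-dihydroxypropan-2-yl)oxy]-3-methoxyphenyl}-2-[4-(3-hydroxypropyl)-2,6-dimethoxyphenoxy]propane-1,3-diol | COc1cc([C@H](O)[C@@H](CO)Oc2c(OC)cc(CCCO)cc2OC)ccc1OC(CO)CO | target

## Step count and risks
Total step count: 13 (aldehyde fragment 2, imide fragment 5, after union 6).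
Longest linear sequence: 11 steps (steps 3 to 13, from 6).

Three steps most likely to fail:

**Step 11, Mitsunobu inversion at C7.**
- Risk: the carbinol is hindered and para-alkoxy-activated, so partial ionisation can erode the erythro/threo ratio, and elimination to the enol ether is possible. Only the diastereomer ratio is at stake, because C8 stays fixed.
- Fallback: it sets out from 20 and comes back at 23, skipping 22. Alcohol 20 is oxidised with Dess–Martin periodinane and NaHCO3 in CH2Cl2 to the (2R)-α-aryloxy ketone F3. This is reduced at once with Zn(BH4)2 in Et2O at −40 °C.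
- Stereocontrol: zinc chelates the carbonyl and the aryloxy oxygen, and hydride arrives from the side of the C8 hydrogen, giving the erythro alcohol 23. Neutral oxidation and cold reduction limit epimerisation at C8, and the minor threo isomer (20) is recycled.

**Step 8, boron aldol.**
- Risk: the bulky, Lewis-basic 2,6-dimethoxyphenoxy group may slow enolisation with Bu2BOTf or lower the syn selectivity.
- Fallback: it sets out from 12 (with 5) and comes back at 19. Acid 12 is coupled with (S)-4-benzylthiazolidine-2-thione (EDC·HCl, DMAP, CH2Cl2) to the N-acylthiazolidinethione F1.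
- Soft enolisation with TiCl4, iPr2NEt and N-methylpyrrolidinone in CH2Cl2 at −78 °C, then addition of 5, gives the same-sense syn aldol adduct F2. Its very labile auxiliary is displaced directly by NaBH4 in THF/EtOH to give 19.

**Step 2, Mitsunobu etherification.**
- Risk: the secondary alcohol is flanked by two CH2OTBS groups and may react sluggishly.
- Fallback: it sets out from 3 and comes back at 5, so 2 is not needed. Vanillin is alkylated with diethyl bromomalonate (K2CO3, DMF, rt) to diethyl 2-(4-formyl-2-methoxyphenoxy)malonate F4.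
- LiAlH4 in THF reduces both esters and the aldehyde to the triol 2-[4-(hydroxymethyl)-2-methoxyphenoxy]propane-1,3-diol F5. Activated MnO2 in acetone reoxidises only the benzylic alcohol to 4-[(1,3-dihydroxypropan-2-yl)oxy]-3-methoxybenzaldehyde F6. TBSCl (2.2 equiv) and imidazole in DMF then give 5.

## Further compounds
F1 | step 8 | (S)-4-benzyl-3-(2-{4-[3-(TBSO)propyl]-2,6-dimethoxyphenoxy}acetyl)thiazolidine-2-thione | O=C(COc1c(OC)cc(CCCO[Si](C)(C)C(C)(C)C)cc1OC)N1[C@@H](Cc2ccccc2)CSC1=S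
F2 | step 8 | syn aldol adduct on the (4S)-thiazolidinethione, (2S,3R)-acyl chain | COc1cc([C@@H](O)[C@@H](C(=O)N3[C@@H](Cc4ccccc4)CSC3=S)Oc2c(OC)cc(CCCO[Si](C)(C)C(C)(C)C)cc2OC)ccc1OC(CO[Si](C)(C)C(C)(C)C)CO[Si](C)(C)C(C)(C)C
F3 | step 11 | (2R)-3-(TBSO)-1-(4-{[1,3-bis(TBSO)propan-2-yl]oxy}-3-methoxyphenyl)-2-{4-[3-(TBSO)propyl]-2,6-dimethoxyphenoxy}propan-1-one | COc1cc(C(=O)[C@@H](CO[Si](C)(C)C(C)(C)C)Oc2c(OC)cc(CCCO[Si](C)(C)C(C)(C)C)cc2OC)ccc1OC(CO[Si](C)(C)C(C)(C)C)CO[Si](C)(C)C(C)(C)C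
F4 | step 2 | diethyl 2-(4-formyl-2-methoxyphenoxy)malonate | CCOC(=O)C(Oc1ccc(C=O)cc1OC)C(=O)OCC
F5 | step 2 | 2-[4-(hydroxymethyl)-2-methoxyphenoxy]propane-1,3-diol | COc1cc(CO)ccc1OC(CO)CO
F6 | step 2 | 4-[(1,3-dihydroxypropan-2-yl)oxy]-3-methoxybenzaldehyde | COc1cc(C=O)ccc1OC(CO)CO
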